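Beside our flask stands a neighbour charged with 0.080 M of substrate, and we want one number that serves both.

substrate 0.020 M; reagent 0.0190 M; initiator 1.0 mM; time 15 min

    2 substrate → self-condensation product (k1 = 0.0015 M⁻¹ s⁻¹)
    substrate + initiating radical → chain carrier (k2 = 1.1 × 10⁶ M⁻¹ s⁻¹)
    reagent + chain carrier → target + initiating radical (k3 = 42000 M⁻¹ s⁻¹)
    initiator → 2 initiating radical (k4 = 0.0043 s⁻¹)
    2 chain carrier → ended chains (k5 = 9.7 × 10⁶ M⁻¹ s⁻¹)

* the state of affairs at 15 min: stopped, and by what, or still going (it is still moving / all of the substrate has reacted / forward and back rates have come level)
* conversion of substrate at 15 min
* amount of target at 15 min, in percent of the substrate charged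

- percentages count the substrate that a species holds: one ended chains or self-condensation product counts as two
- a doubled species enters its step squared and goes two at a time
- the reaction counts as stopped when no species that holds the substrate changes by six tenths of a point or more over the second half of the time
- run time (flask): 15 min

The first step is slow: its half-life of 278 min is far longer than the 15 min allowed, so we set it aside. The next two steps form the chain, and the third runs at its constant times c(reagent) times c(chain carrier), so at a given c(chain carrier) reagent decays pseudo-first-order, with c(chain carrier) as a factor in its rate constant. The last two steps fix that level, because radicals born from initiator balance chain carrier lost in pairs, giving c(chain carrier) = 6.66 × 10⁻⁷ M at the start. So we define the chain clock, the rate constant of reagent decay, the third step's constant times that level: 0.0280 s⁻¹. The level follows the root of the initiator, so the logarithm of the reagent's share falls by twice the clock over the initiator's constant, times the fraction of that root already lost.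

But each radical that ends locks one substrate without using reagent, and the spare substrate is 1.00 mM. Half of the initiator covers it, at 2.7 min. The clock then leaves 2.22 % of the reagent, and substrate, which also feeds ended chains, should reach zero first. We expect target between 92.9 % and 95.0 %.

The forecast gives all of the substrate has reacted, conversion 100 % and target 94 %, within 92.5 % to 95 %, after which “the initiating radical simply accumulates”.

The flask gives all of the substrate has reacted, conversion 100 % and target 94.1 %, with 0.99 % of the reagent left at 15.0 min. At 1.50 min the clock gives 10.1 % of the reagent, and the flask holds 10.2 %. The neighbour has the same initiator, so the same clock gives 0.00147 % of its reagent at 15.0 min. That neighbour holds 0 % of its reagent, 23.7 % target and 63 % of its substrate unreacted.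

The rate constants were set for the occasion; the flask was simulated.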